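I start from these amounts, with the steps and the questions beside them.

- theta: starting complex 14 mM; incoming ligand 1.80 equiv; time 12 s
- zeta: starting complex 14 mM; incoming ligand 1.20 equiv; time 12 s

    complex with two exchanged + incoming ligand ⇌ leaving ligand + complex with three exchanged (K1 = 8.5, k1 = 0.159 L mol⁻¹ s⁻¹)
    leaving ligand + starting complex ⇌ idle adduct, settled at all times (K2 = 10000 L mol⁻¹)
    starting complex + incoming ligand ⇌ leaving ligand + complex with one exchanged (K3 = 23.2, k3 = 4.99 L mol⁻¹ s⁻¹)
    complex with one exchanged + incoming ligand ⇌ leaving ligand + complex with two exchanged (K4 = 0.37, k4 = 0.378 L mol⁻¹ s⁻¹)

* part of the starting complex that has reacted at the end, theta
* part of the starting complex that has reacted at the end, zeta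
* what raising the equivalents of incoming ligand from its lowest to its highest value here does to the part of the starting complex that has reacted (changes below 5 percentage points count as none) (no change / it falls / it rises)

- for leaving ligand the idle adduct is counted in
- what has gone from starting complex into another species counts as reacted, even if it can come back
- run time (theta): 12 s

I follow one leaving ligand in zeta. Freed by the first exchange, it either enters the idle adduct or stays free, and at the start the odds for the adduct are 140 to one, so nearly all of it ends up bound while [starting complex] stands near its charge. The first exchange, with a forward half-life of 8.3 s as charged in zeta, also runs well ahead of the second at 110 s. I therefore let each incoming ligand spent cost two starting complexes, one exchanged and one held in the adduct, which makes the starting complex the limiting reagent.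

[Starting complex] then falls at twice the rate of step 3 and [incoming ligand] at that rate once, so the logarithm of the fraction of incoming ligand left over the fraction of starting complex left grows in a straight line with time. At the end it stands at 1.17 in zeta and 2.18 in theta. This is the pair clock: k3 times the time times the excess of twice the charged [incoming ligand] over the charged [starting complex]. Solving it with the two losses tied gives 79.3% reacted for zeta and 91.6% for theta, a rise of 12 percentage points.

A neighbour of zeta looks nearly the same, with equal equivalents and equal time but 3.5 mM of starting complex. Its adduct odds still give 97.2% at the start, but its clock runs at a quarter of zeta's pace, so I expect it to end far behind zeta.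

The forecast says 92.5% for theta and 80% for zeta, a little above mine, and of the part reacted, on going from the lower to the higher equivalents of incoming ligand, that it rises, on the ground that “each first exchange removes about two starting complexes”. The flask gives 90.8% for theta and 79.1% for zeta, so it rises by 12 points.

At 12.0 s zeta holds 21% of its starting complex and 66% of its incoming ligand, so the pair clock read from these amounts stands at 1.15, against 1.17 reckoned. For the neighbour with 3.5 mM the clock is 0.293, which gives 36.9% reacted. That flask holds 63.6% of its starting complex at 12.0 s, and its part reacted is 36.4%.

(The rate constants belong to no real substance; no experiment stands behind them.)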